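**Plan**

- Numbering: ring A runs from C1 (carbon substituent) to C6; ring B runs from C1' (ether oxygen) to C6', with C2' carrying the carbon substituent.
- Retrosynthesis: both CH2OH groups go back to formyl groups. The C5–Br and C4'–Br bonds are then cut together, because C5 is the only open carbon ortho to the C4 hydroxyl and C4' the only open carbon ortho to the C5' hydroxyl. The three phenols are then masked as methyl ethers, and last the O–C1' bond of the diaryl ether is cut.
- The C2 bromine lies ortho to no hydroxyl and cannot be placed by phenol direction, so it is bought in with 2-bromoisovanillin.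
- Forward: the two purchased benzaldehydes are joined by displacement of fluoride, the methyl ethers are cleaved, two bromines are introduced in one operation, and the two formyl groups are reduced. No ring is built.
- The target has no stereocentre; the only selectivity to secure is regiochemical (C5 over C6, C4' over C3').

Key step: step 3

Assumption: both building blocks, 2-bromoisovanillin and 2-fluoro-3,4-dimethoxybenzaldehyde, are taken as catalogue chemicals.

**Step 1**
Reactants: 1 2-bromo-3-hydroxy-4-methoxybenzaldehyde (2-bromoisovanillin); 2 2-fluoro-3,4-dimethoxybenzaldehyde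
Product: 3 2-bromo-3-(6-formyl-2,3-dimethoxyphenoxy)-4-methoxybenzaldehyde
Conditions: Cs2CO3 (1.5 equiv), 2 (1.2 equiv), DMSO, 100 °C, Ar
Reagents that add atoms: none
Why: Nucleophilic aromatic substitution by addition–elimination, in which the cesium phenoxide of 1 adds to the fluorine-bearing C2 of 2, the ortho-formyl group stabilises the Meisenheimer adduct and fluoride is expelled, a well-known way from 2-fluorobenzaldehydes and phenols to ortho-formyl diaryl ethers, while the bromide of 1 is a far poorer nucleofuge on a ring deactivated as its phenoxide, so self-condensation should not compete.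

**Step 2**
Reactants: 3 2-bromo-3-(6-formyl-2,3-dimethoxyphenoxy)-4-methoxybenzaldehyde
Product: 4 2-bromo-3-(6-formyl-2,3-dihydroxyphenoxy)-4-hydroxybenzaldehyde
Conditions: BBr3 (7 equiv), CH2Cl2, −78 °C to rt; then ice-water
Reagents that add atoms: none
Why: Lewis acid ether cleavage with BBr3, in which boron binds each methoxy oxygen and bromide removes the methyl group by SN2 attack, a path closed to the diaryl ether (two sp2 carbons on oxygen) and to the aryl bromide, and aqueous work-up hydrolyses the aryl borates and any boron adducts of the formyl groups, as in the routine BBr3 demethylation of methoxybenzaldehydes.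

**Step 3**
Reactants: 4 2-bromo-3-(6-formyl-2,3-dihydroxyphenoxy)-4-hydroxybenzaldehyde
Product: 6 2,5-dibromo-3-(4-bromo-6-formyl-2,3-dihydroxyphenoxy)-4-hydroxybenzaldehyde, via ring-B monobromide 5 (not isolated)
Conditions: Br2 (2.05 equiv, added dropwise), NaOAc (3 equiv), AcOH–CH2Cl2, 0 °C to rt, dark
Reagents that add atoms: bromine, BrBr
Why: Each bromination is an electrophilic aromatic substitution in which Br2 attacks the carbon ortho to a free phenol to give an arenium ion stabilised by the oxygen lone pair, after which acetate removes the ring proton and buffers the HBr. The closest known reaction type is the ortho-bromination of hydroxybenzaldehydes with bromine in buffered acetic acid, as in the conversion of vanillin to 5-bromovanillin, of protocatechualdehyde to its 5-bromide and of 2,3,4-trihydroxybenzaldehyde to its 5-bromide. No ring closes and no stereocentre is formed. On ring A the C4 hydroxyl has one open ortho carbon, C5, because C3 bears the aryloxy group, while C6 is meta to that hydroxyl and ortho to the formyl group and should stay untouched. On ring B, C4' is ortho to the C5' hydroxyl, para to the C1' ether oxygen and meta to the formyl group, whereas the only other free carbon, C3', is merely para to the C6' hydroxyl and feels the ortho-formyl deactivation, so the electron-richer ring B should react first at C4' and ring A second at C5. Holding bromine at two equivalents, adding it slowly in the cold and buffering with NaOAc should hold back a third bromination at C3', oxidation of the catechol to an ortho-quinone and ipso-bromodeformylation para to the phenols.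

**Step 4**
Reactants: 6 2,5-dibromo-3-(4-bromo-6-formyl-2,3-dihydroxyphenoxy)-4-hydroxybenzaldehyde
Product: 7 [2,5-dibromo-3-(4-bromo-2,3-dihydroxy-6-(hydroxymethyl)phenoxy)-4-hydroxyphenyl]methanol (target)
Conditions: NaBH4 (4 equiv), THF–H2O, 0 °C to rt, Ar; then pH 6 phosphate buffer
Reagents that add atoms: none
Why: Hydride reduction of aromatic aldehydes with NaBH4, which tolerates free phenols when used in excess (as in the classic reduction of vanillin to vanillyl alcohol in alkaline water), leaves the aryl bromides and the diaryl ether alone, and the quench is held near pH 6 so that the para-hydroxybenzyl alcohols do not ionise to quinone methides.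

**Compound list**

1 | 2-bromo-3-hydroxy-4-methoxybenzaldehyde (2-bromoisovanillin) | COc1ccc(C=O)c(Br)c1O | starting material
2 | 2-fluoro-3,4-dimethoxybenzaldehyde | COc1ccc(C=O)c(F)c1OC | starting material
3 | 2-bromo-3-(6-formyl-2,3-dimethoxyphenoxy)-4-methoxybenzaldehyde | COc1ccc(C=O)c(Br)c1Oc1c(C=O)ccc(OC)c1OC | intermediate
4 | 2-bromo-3-(6-formyl-2,3-dihydroxyphenoxy)-4-hydroxybenzaldehyde | O=Cc1ccc(O)c(Oc2c(C=O)ccc(O)c2O)c1Br | intermediate
5 | 2-bromo-3-(4-bromo-6-formyl-2,3-dihydroxyphenoxy)-4-hydroxybenzaldehyde | O=Cc1ccc(O)c(Oc2c(C=O)cc(Br)c(O)c2O)c1Br | intermediate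
6 | 2,5-dibromo-3-(4-bromo-6-formyl-2,3-dihydroxyphenoxy)-4-hydroxybenzaldehyde | O=Cc1cc(Br)c(O)c(Oc2c(C=O)cc(Br)c(O)c2O)c1Br | intermediate
7 | [2,5-dibromo-3-(4-bromo-2,3-dihydroxy-6-(hydroxymethyl)phenoxy)-4-hydroxyphenyl]methanol | OCc1cc(Br)c(O)c(Oc2c(CO)cc(Br)c(O)c2O)c1Br | target

**Step count and risks**

Total step count: 4. Longest linear sequence: 4 steps (from 1 or 2 to 7).

Steps most likely to fail:

Step 1. The addition–elimination may stall, because both partners carry two ortho substituents around the reacting centres and the methoxy group para to the formyl group of 2 weakens its activation. Forcing the temperature could then let phenoxide attack the formyl-activated C2 bromide of the product. The fallback sets out from 1 and reverses the polarity of the aryl transfer. Purchasable 3-hydroxy-2-iodo-4-methoxybenzaldehyde would be O-methylated (MeI, K2CO3, DMF) to 2-iodo-3,4-dimethoxybenzaldehyde F1. F1 would be oxidised at iodine (mCPBA, TsOH·H2O, MeCN) and trapped with 1,3,5-trimethoxybenzene to give (6-formyl-2,3-dimethoxyphenyl)(2,4,6-trimethoxyphenyl)iodonium 4-methylbenzenesulfonate F2. Phenol 1 would then be arylated with F2 (K2CO3, MeCN, 50 °C) by ligand coupling at trivalent iodine, a metal-free process known to tolerate ortho substituents on both partners, with the electron-rich trimethoxyphenyl group staying on iodine. This comes back to the route at 3.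

Step 3. Regiocontrol on ring B may erode through attack at C3', para to the C6' hydroxyl, either in competition with C4' or as a third bromination. The free catechol may also be oxidised by bromine to an ortho-quinone. The fallback sets out from 3 and differentiates the phenols before bromination. LiCl in DMF at 140 °C should cleave by SN2 only the two methoxy groups para to formyl groups (on C4 and C5'), giving 2-bromo-3-(6-formyl-3-hydroxy-2-methoxyphenoxy)-4-hydroxybenzaldehyde F3. With the C6' oxygen still methylated there is no catechol to oxidise and C3' has no para hydroxyl, so Br2 (2 equiv, NaOAc, AcOH) should be directed only to C5 and C4', giving 2,5-dibromo-3-(4-bromo-6-formyl-3-hydroxy-2-methoxyphenoxy)-4-hydroxybenzaldehyde F4. BBr3 in CH2Cl2 then removes the last methyl group and comes back to the route at 6.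

Step 4. In alkaline borohydride the substrate exists as a polyphenoxide, so hydride addition to the formyl groups is slowed and the catecholate is exposed to aerial oxidation. On acidification the para-hydroxybenzyl alcohols can ionise to quinone methides and give ethers or oligomers. The fallback sets out from 6 and reduces a neutral, protected substrate. Ac2O and pyridine would give 4-acetoxy-3-(2,3-diacetoxy-4-bromo-6-formylphenoxy)-2,5-dibromobenzaldehyde F5. NaBH4 in THF–EtOH at −20 °C should reduce only the two aldehydes to give 4-acetoxy-3-[2,3-diacetoxy-4-bromo-6-(hydroxymethyl)phenoxy]-2,5-dibromobenzyl alcohol F6. Hydrazine hydrate in THF at 0 °C then removes the aryl acetates under near-neutral conditions and comes back to the route at 7.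

**Further compounds**

F1 | step 1 | 2-iodo-3,4-dimethoxybenzaldehyde | COc1ccc(C=O)c(I)c1OC
F2 | step 1 | (6-formyl-2,3-dimethoxyphenyl)(2,4,6-trimethoxyphenyl)iodonium 4-methylbenzenesulfonate | COc1cc(OC)c([I+]c2c(C=O)ccc(OC)c2OC)c(OC)c1.Cc1ccc(cc1)S([O-])(=O)=O
F3 | step 3 | 2-bromo-3-(6-formyl-3-hydroxy-2-methoxyphenoxy)-4-hydroxybenzaldehyde | O=Cc1ccc(O)c(Oc2c(C=O)ccc(O)c2OC)c1Br
F4 | step 3 | 2,5-dibromo-3-(4-bromo-6-formyl-3-hydroxy-2-methoxyphenoxy)-4-hydroxybenzaldehyde | O=Cc1cc(Br)c(O)c(Oc2c(C=O)cc(Br)c(O)c2OC)c1Br
F5 | step 4 | 4-acetoxy-3-(2,3-diacetoxy-4-bromo-6-formylphenoxy)-2,5-dibromobenzaldehyde | CC(=O)Oc1c(Br)cc(C=O)c(Br)c1Oc1c(C=O)cc(Br)c(OC(C)=O)c1OC(C)=O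
F6 | step 4 | 4-acetoxy-3-[2,3-diacetoxy-4-bromo-6-(hydroxymethyl)phenoxy]-2,5-dibromobenzyl alcohol | CC(=O)Oc1c(Br)cc(CO)c(Br)c1Oc1c(CO)cc(Br)c(OC(C)=O)c1OC(C)=O
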